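**Conventions.** Decalin numbering: ring A = C1–C4, C5, C10; ring B = C5–C10; C11 = methylidene carbon on C4; C15 = CH2 between C9 and the six-membered oxygenated ring. "α" is the face of the decalin that carries H-10, "β" the other face. Compounds are numbered 1–30 as in the steps and in the list at the end. The ones that carry the argument are 4 (benzylic bromide), 6 (siloxydiene), 7 (pulegone), 11, 15, 19, 21 (dienophile), 22 (cycloadduct), 27, 28, 29 and 30 (target).

## Analysis of the target

The target 30 is a rearranged drimane (avarane-type) sesquiterpenoid. It is a cis-fused decalin whose C9 is joined through C15 to a 2-hydroxy-5-methoxy-1,4-benzoquinone and whose C4 carries an exocyclic methylidene (C11). Four contiguous stereocentres, C5, C10, C9 and C8, sit along ring B, and two of them (C5, C9) are quaternary; the absolute configuration is (5R,8R,9R,10S). The C5 methyl, H-10, the C8 methyl and C15 all lie on the α face, and the C9 methyl alone is β, so the ring fusion is cis and the two methyl groups on C8 and C9 are trans. The hydroxyquinone is a redox-active vinylogous acid that will not survive enolates, ylides, hydrazine or hot alkali. The 1,1-disubstituted C4=C11 alkene can migrate into ring A under acid. The difficulty lies in the two quaternary carbons flanking the C10 methine, and in a cis fusion and C8/C9 relationship that the usual trans-decalin building blocks do not supply. The feature used here is that the cis C5-methyl/C10-hydrogen pair, with an oxidisable C4 next to C5, is the retron of a Diels–Alder adduct: a ring-B 2-methylcyclohex-2-enone (C5=C10, C6 carbonyl) plus a 1-oxygenated butadiene supplying C1–C4.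

## Retrosynthetic reasoning

**30 ⇒ 29 ⇒ 28.** No skeletal bond is cut. Target 30 comes from dimethoxyquinone 29 by exchange of one methoxy group for hydroxyl, and 29 from tetramethoxyarene 28 by oxidative demethylation. The arene is the carrier of the quinone because it tolerates every earlier step, and because it is symmetric about the C15 axis, so only one quinone can form. The forward steps must spare the C4 methylidene and must distinguish the two methoxy groups of 29.

**28 ⇒ 27.** The C4=C11 bond is cut to the C4 ketone 27. The alkene is placed after all acidic and reductive steps, and a carbonyl at C4 is what a C4 oxygen from the cycloaddition becomes. The forward olefination has to work on a ketone next to the quaternary C5.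

**27 ⇒ 26 ⇒ 23 ⇒ 22.** These are functional-group changes only. The C4 ketone comes from alcohol 26. The C6 methylene comes from the C6 ketone of 23, which is needed only to activate the dienophile. The saturated C2–C3 bond comes from the alkene of cycloadduct 22. The C6 ketone must go before C4 is oxidised, because a 2,2-disubstituted 1,3-diketone would cleave, and it must go while the C4 oxygen is still silylated, so that no retro-aldol opening of ring A can occur.

**22 ⇒ 21 + 6 (key disconnection).** C1–C10 and C4–C5 are cut, which removes ring A and leaves enone 21 and diene 6. This cut is chosen because suprafacial addition across C5=C10 gives the cis relationship of the C5 methyl and H-10 by mechanism, forms the quaternary C5 with its methyl already in place, and delivers oxygen at C4. It also makes the route convergent: ring B arrives with C8 and C9 already set. The forward reaction must overcome the hindrance of a β-carbon next to a quaternary centre, must bond the siloxy terminus to C5, and must add to the face opposite the arylmethyl group.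

**21 ⇒ 20 ⇒ 19.** The C5–CH3 bond is cut to α-iodoenone 20 and then to enone 19. Putting the methyl on last keeps the transposition chemistry on the simplest enone and uses the only nucleophilic position of 19.

**19 ⇒ 18 ⇒ 16 ⇒ 15.** The carbonyl is moved from C6 back to C10 through allylic alcohol 18 and epoxy ketone 16 to enone 15. The quaternary C9 can only be built by enolate alkylation next to a carbonyl, that is with the carbonyl at C10, whereas the cycloaddition needs it at C6; a 1,3-transposition reconciles the two.

**15 ⇒ 13 ⇒ 11 + 4.** The C9–CH3 bond and then the C9–C15 bond are cut, leading to enone 11 and bromide 4. The order matters: the second electrophile enters anti to the neighbouring C8 methyl, so the methyl group must come second to end trans to the C8 methyl and leave the arylmethyl group cis to it.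

**11 ⇒ 9 ⇒ 8 ⇒ 7.** Enone 11 is traced to pulegone 7 through sulfide 9 and epoxide 8. Compound 7 supplies the C8 stereocentre from the chiral pool, and the sulfur places the double bond on the side away from the methyl group without relying on regioselective enolisation.

**4 ⇒ 3 ⇒ 1 and 6 ⇒ 5.** The bromide is taken back through alcohol 3 to arene 1 (one C–C bond, by lithiation and hydroxymethylation). The diene is taken back to crotonaldehyde 5 by O-silylation.

## Alternatives that were turned down

**Alternative 1:** An intramolecular Diels–Alder reaction cuts C5–C10 and C8–C9 and leads back to an open-chain triene aldehyde A2. In A2 an (E)-2-methyl-enal (C9=C10) is tethered through C1–C4 to a diene (C5–C8) whose C5=C6 bond holds the tether Z. Forward, Me2AlCl would promote an endo cyclisation to the cis-fused octalin aldehyde A1, closing both rings at once.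
- For it: four stereocentres, both quaternary carbons included, come from alkene geometry in one step; the closure is intramolecular, which helps congested bond formation; there is no activating ketone to excise. On these points it is stronger than the chosen route.
- Against it: A2 needs three defined alkenes, one of them a Z-trisubstituted diene terminus that reaches the s-cis form poorly and can undergo a [1,5]-hydrogen shift from C4. The absolute sense rests on the single C4 stereocentre. After cyclisation the aryl group still has to be added to a neopentyl aldehyde and the benzylic oxygen removed, and the C6=C7 alkene reduced.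
- Comparison: the chosen route offers two simple, separately checked partners, with C8 and C9 fixed from the chiral pool before the risky step and fewer geometric elements to control. Overall step count would be similar.

**Alternative 2:** A protonation-initiated (class two) terpene cyclase variant would fold the achiral (2E,6E)-farnesyl arene A4 into A3 in one step. It would form C4–C5 and C9–C10, then shift two hydrides and two methyl groups so that methyls end on C9 and C5, and finally lose a proton from C11. A3 is the same compound as 28.
- For it: step economy is unbeatable, about four steps to 30 with no protecting groups. On this point it is clearly stronger.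
- Against it: the all-anti shift sequence from a chair–chair drimanyl cation leads to the trans-fused series with the other C8 configuration. The target needs a different folding and a non-anti event at C5, a different C8 outcome, and a specific terminating deprotonation, all with a bulky tetramethoxyaryl substrate. No defined catalyst can be named for this, so the step cannot be defended as known chemistry.
- Comparison: the chosen route offers predictability instead, since every centre is set by an understood control element.

**Alternative 3:** A hydrogen-atom-transfer radical closure cuts C5–C6 and leads to A6, a ring-A cyclohexane with a C4 ketal, an exocyclic methylene on C5 and a vinyl ketone on C9. Forward, Fe(acac)3 and PhSiH3 would give a tertiary C5 radical that adds to the terminal vinyl carbon C6, closing ring B to the C8 ketone A5.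
- For it: radical conjugate addition is mild and well suited to forming the quaternary C5, and the C8 ketone is a productive handle for the C8 methyl. On these points it is as strong as or stronger than a hindered cycloaddition.
- Against it: the cis ring fusion is not enforced; it depends on which face of the planar C5 radical bonds. A6 needs a quaternary C9 outside the ring with defined configuration relative to C10, which is harder to control than a ring alkylation. The C8 methyl would still need methylenation of a ketone next to C9 and a face-selective hydrogenation.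
- Comparison: the chosen route offers a cis fusion guaranteed by suprafacial addition and a C8/C9 relationship set by alkylation order on a ring.

Key step: step 14

Remark on the chemistry: centres that are erased later (spiro carbon of 8, C2 of 9 and 10, C6 of 13, oxirane carbons of 16, carbinol carbon of 18, C4 of 22–26) need not be single epimers. Names and SMILES show the epimer expected to predominate, and 8–10 are drawn with the erased centre open.

## Route

Step 1
Reactants: 1 1,2,4,5-tetramethoxybenzene
Product: 3 (2,3,5,6-tetramethoxyphenyl)methanol, via aryllithium 2 (not isolated)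
Conditions: n-BuLi, TMEDA, THF, 0 °C; paraformaldehyde, 0 °C → rt; H2O
Reagents that add atoms: paraformaldehyde (as formaldehyde), C=O
Why: The ring hydrogen between two methoxy groups is removed by directed ortho-lithiation and the aryllithium adds to formaldehyde (1,2-addition) to give the benzylic alcohol.

Step 2
Reactants: 3 (2,3,5,6-tetramethoxyphenyl)methanol
Product: 4 3-(bromomethyl)-1,2,4,5-tetramethoxybenzene
Conditions: PBr3, Et2O, 0 °C
Reagents that add atoms: phosphorus tribromide, BrP(Br)Br
Why: Standard conversion of an electron-rich benzylic alcohol into its bromide through the phosphite ester and bromide displacement.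

Step 3
Reactants: 5 (E)-but-2-enal (crotonaldehyde)
Product: 6 (E)-1-(tert-butyldimethylsilyloxy)buta-1,3-diene
Conditions: TBSOTf, Et3N, Et2O, 0 °C → rt
Reagents that add atoms: tert-butyldimethylsilyl trifluoromethanesulfonate, CC(C)(C)[Si](C)(C)OS(=O)(=O)C(F)(F)F
Why: O-Silylation of the aldehyde with loss of a γ-proton (silyl dienol ether formation) gives mainly the E diene; any Z isomer cannot reach the s-cis form and is a bystander in step 14.

Step 4
Reactants: 7 (R)-pulegone, (5R)-5-methyl-2-(propan-2-ylidene)cyclohexan-1-one
Product: 8 (6R)-2,2,6-trimethyl-1-oxaspiro[2.5]octan-4-one (pulegone oxide; both spiro epimers)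
Conditions: 30% H2O2, LiOH (cat.), MeOH, 0 °C → rt
Reagents that add atoms: hydrogen peroxide, OO
Why: Weitz–Scheffer nucleophilic epoxidation of the exocyclic enone; the methyl-bearing stereocentre is untouched and both spiro epimers serve in step 5.

Step 5
Reactants: 8 pulegone oxide
Product: 9 (5R)-5-methyl-2-(phenylsulfanyl)cyclohexan-1-one (C2 epimers)
Conditions: PhSH, NaH (cat.), THF, reflux
Reagents that add atoms: thiophenol, Sc1ccccc1
Why: Thiolate opens the oxirane at the carbon α to the ketone and the resulting β-alkoxide fragments by retro-aldol with loss of acetone, which leaves sulfur only on the α-carbon remote from the methyl group.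

Step 6
Reactants: 9 (5R)-5-methyl-2-(phenylsulfanyl)cyclohexan-1-one
Product: 11 (R)-5-methylcyclohex-2-en-1-one, via sulfoxide 10 (not isolated)
Conditions: mCPBA, CH2Cl2, −78 °C; then CaCO3, toluene, 110 °C
Reagents that add atoms: none
Why: Oxidation to the sulfoxide and thermal syn-elimination (sulfoxide pyrolysis) place the double bond regiospecifically on the side where the sulfur was; the stereocentre is not involved.

Step 7
Reactants: 11 (R)-5-methylcyclohex-2-en-1-one; 4 3-(bromomethyl)-1,2,4,5-tetramethoxybenzene
Product: 13 (5R,6S)-5-methyl-6-[(2,3,5,6-tetramethoxyphenyl)methyl]cyclohex-2-en-1-one, via lithium dienolate 12 (not isolated)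
Conditions: LiN(iPr)2, THF, −78 °C; then 4, −78 → −20 °C
Reagents that add atoms: none
Why: Kinetic α′-deprotonation gives the cross-conjugated dienolate, which is C-alkylated by the benzylic bromide mainly anti to the C5 methyl (enolate alkylation); the new centre is re-enolised in step 8, so its configuration is immaterial.

Step 8
Reactants: 13 (5R,6S)-5-methyl-6-[(2,3,5,6-tetramethoxyphenyl)methyl]cyclohex-2-en-1-one
Product: 15 (5R,6R)-5,6-dimethyl-6-[(2,3,5,6-tetramethoxyphenyl)methyl]cyclohex-2-en-1-one, via lithium enolate 14 (not isolated)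
Conditions: LiN(iPr)2, THF, −78 → −40 °C; MeI, DMPU, −78 → 0 °C
Reagents that add atoms: iodomethane, CI
Why: In enolate 14 the C5 methyl sits pseudoaxial to avoid allylic strain with the arylmethyl group, and iodomethane attacks the opposite face (enolate alkylation), so the new methyl ends trans to the C5 methyl and the arylmethyl group cis to it; this sets the quaternary C9 of the target.

Step 9
Reactants: 15 (5R,6R)-5,6-dimethyl-6-[(2,3,5,6-tetramethoxyphenyl)methyl]cyclohex-2-en-1-one
Product: 16 (1R,3R,4R,6R)-3,4-dimethyl-3-[(2,3,5,6-tetramethoxyphenyl)methyl]-7-oxabicyclo[4.1.0]heptan-2-one (oxirane anti to the C4 methyl expected to predominate)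
Conditions: 30% H2O2, aq. NaOH (cat.), MeOH, 0 °C
Reagents that add atoms: hydrogen peroxide, OO
Why: Weitz–Scheffer epoxidation at the unhindered β-carbon; the ketone has no epimerisable α-hydrogen and both oxirane epimers converge at 19.

Step 10
Reactants: 16 epoxy ketone
Product: 18 (1R,4R,5R)-4,5-dimethyl-4-[(2,3,5,6-tetramethoxyphenyl)methyl]cyclohex-2-en-1-ol, via epoxy hydrazone 17 (not isolated)
Conditions: N2H4·H2O, AcOH (cat.), MeOH, 0 °C → rt
Reagents that add atoms: none
Why: Wharton transposition: the hydrazone opens the oxirane to a hydroxy vinyl diazene that loses N2, which moves the oxygen from the carbon next to the quaternary centre to the far end of the allyl unit; the two ring stereocentres are not touched.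

Step 11
Reactants: 18 allylic alcohol
Product: 19 (4R,5R)-4,5-dimethyl-4-[(2,3,5,6-tetramethoxyphenyl)methyl]cyclohex-2-en-1-one
Conditions: Dess–Martin periodinane, CH2Cl2, rt
Reagents that add atoms: none
Why: Dess–Martin oxidation of a secondary allylic alcohol to the enone under neutral conditions; it removes the carbinol centre and completes the 1,3-carbonyl transposition.

Step 12
Reactants: 19 enone
Product: 20 (4R,5R)-2-iodo-4,5-dimethyl-4-[(2,3,5,6-tetramethoxyphenyl)methyl]cyclohex-2-en-1-one
Conditions: I2, pyridine, CH2Cl2, 0 °C → rt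
Reagents that add atoms: iodine, II
Why: α-Iodination of the enone by pyridine conjugate addition, iodination of the enolate and elimination, a sequence established for 4,4-disubstituted cyclohexenones; I2 without an oxidant does not iodinate the arene.

Step 13
Reactants: 20 α-iodoenone
Product: 21 (4R,5R)-2,4,5-trimethyl-4-[(2,3,5,6-tetramethoxyphenyl)methyl]cyclohex-2-en-1-one
Conditions: MeB(OH)2, PdCl2(dppf) (cat.), K3PO4, 1,4-dioxane/H2O, 80 °C
Reagents that add atoms: methylboronic acid, CB(O)O
Why: Suzuki–Miyaura coupling: oxidative addition of zerovalent palladium into the vinyl C–I bond, methyl transfer from boron and reductive elimination install the future C5 methyl.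

Step 14
Reactants: 21 ring-B enone; 6 (E)-1-(tert-butyldimethylsilyloxy)buta-1,3-diene
Product: 22 (3R,4R,4aS,8S,8aR)-8-[(tert-butyldimethylsilyl)oxy]-3,4,8a-trimethyl-4-[(2,3,5,6-tetramethoxyphenyl)methyl]-3,4,4a,5,8,8a-hexahydronaphthalen-1(2H)-one (cis-fused; 4β-silyloxy, Δ2, 6-ketone in decalin numbering)
Conditions: 6 (3 equiv), Me2AlCl (2.2 equiv), CH2Cl2, −78 → −20 °C; H2O
Reagents that add atoms: none
Why: Me2AlCl binds the C6 carbonyl oxygen of 21 and lowers the enone LUMO, and the diene adds in a concerted, asynchronous [4+2] cycloaddition in which the unsubstituted diene terminus bonds to the β-carbon C10 ahead of the bond from the siloxy-bearing terminus to C5 (ortho regiochemistry). The closest known reaction type is the Lewis-acid-promoted Diels–Alder addition of 1-oxygenated butadienes to 2-methylcyclohex-2-enones, which gives cis-fused decalones. Ring A is closed by intermolecular [4+2] annulation onto the C5=C10 bond of the preformed ring B, with both new bonds (C1–C10 and C4–C5) formed on one face. At C5 and C10, suprafacial addition across the ring double bond makes the C5 methyl and H-10 cis, and their absolute sense follows from the face attacked. That face is controlled by ring B: in the reactive half-chair the C8 methyl is pseudoequatorial and the arylmethyl group on C9 pseudoaxial, so the diene bonds to C10 axially and anti to the arylmethyl group, while the other half-chair has an axial C9 methyl on one face and an axial C8 methyl on the other and is blocked on both. At C4, endo placement of the carbonyl puts the siloxy group cis to C6 and trans to the C5 methyl, but this centre is erased in step 17, so endo/exo selectivity is not required. The step therefore needs face selectivity, secured by the C8/C9 substitution, and regioselectivity, secured by the donor on the diene terminus. Me2AlCl also scavenges protons as methane, which protects the acid-labile silyl dienol ether.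

Step 15
Reactants: 22 cycloadduct
Product: 23 (3R,4R,4aS,8S,8aR)-8-[(tert-butyldimethylsilyl)oxy]-3,4,8a-trimethyl-4-[(2,3,5,6-tetramethoxyphenyl)methyl]octahydronaphthalen-1(2H)-one
Conditions: H2 (1 atm), Pd/C, EtOAc, rt
Reagents that add atoms: none
Why: Heterogeneous hydrogenation of the disubstituted ring alkene; ketone, silyl ether and arene are inert and no stereocentre is formed.

Step 16
Reactants: 23 saturated silyloxy ketone
Product: 26 (1S,4aS,5R,6R,8aR)-5,6,8a-trimethyl-5-[(2,3,5,6-tetramethoxyphenyl)methyl]decahydronaphthalen-1-ol, via hydrazone 24 (not isolated), via silyl ether 25 (not isolated)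
Conditions: N2H4·H2O, KOH, diethylene glycol, 130 → 200 °C; then HCl, MeOH, 50 °C
Reagents that add atoms: none
Why: Wolff–Kishner reduction (Huang-Minlon procedure) removes the C6 carbonyl through hydrazone 24; the silyl group keeps the C4 oxygen from becoming an alkoxide β to the ketone (no retro-aldol) and C5 has no hydrogen (no β-elimination). Acid methanolysis then frees the C4 alcohol, including any silyl ether that survived the alkali.

Step 17
Reactants: 26 C4 alcohol
Product: 27 (4aS,5R,6R,8aR)-5,6,8a-trimethyl-5-[(2,3,5,6-tetramethoxyphenyl)methyl]octahydronaphthalen-1(2H)-one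
Conditions: Dess–Martin periodinane, CH2Cl2, rt
Reagents that add atoms: none
Why: Dess–Martin oxidation of the hindered secondary alcohol; the adjacent ring-fusion carbon is quaternary, so the cis fusion cannot epimerise.

Step 18
Reactants: 27 C4 ketone
Product: 28 1,2,4,5-tetramethoxy-3-{[(1R,2R,4aR,8aS)-1,2,4a-trimethyl-5-methylidenedecahydronaphthalen-1-yl]methyl}benzene
Conditions: Ph3PCH3Br, KOtBu, toluene, 90 °C
Reagents that add atoms: methyltriphenylphosphonium bromide, C[P+](c1ccccc1)(c1ccccc1)c1ccccc1.[Br-]
Why: Wittig methylenation with the small, unstabilised ylide, which is reactive enough for a ketone next to a quaternary carbon; enolisation toward C3 is harmless because no epimerisable centre is present.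

Step 19
Reactants: 28 tetramethoxyarene
Product: 29 2,5-dimethoxy-3-{[(1R,2R,4aR,8aS)-1,2,4a-trimethyl-5-methylidenedecahydronaphthalen-1-yl]methyl}cyclohexa-2,5-diene-1,4-dione
Conditions: (NH4)2Ce(NO3)6, MeCN/H2O, 0 °C
Reagents that add atoms: water, O
Why: Oxidative demethylation of a para-dimethoxyarene by tetravalent cerium (two one-electron oxidations, attack of water at the ipso carbons, loss of methanol); the two para pairs give the same quinone by symmetry, and the 1,1-disubstituted alkene is not attacked at 0 °C.

Step 20
Reactants: 29 dimethoxyquinone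
Product: 30 2-hydroxy-5-methoxy-3-{[(1R,2R,4aR,8aS)-1,2,4a-trimethyl-5-methylidenedecahydronaphthalen-1-yl]methyl}cyclohexa-2,5-diene-1,4-dione (target)
Conditions: KOH, MeOH/H2O, rt; then cold dilute HCl
Reagents that add atoms: potassium hydroxide, [K+].[OH-]
Why: Addition–elimination of hydroxide on a vinylogous ester; the methoxy group next to the alkyl substituent is twisted out of conjugation and its carbon is the more electrophilic, which is the known selectivity of 3-alkyl-2,5-dimethoxybenzoquinones. The product forms as its potassium salt, which resists a second hydrolysis, and is freed by cold dilute acid without moving the exocyclic alkene.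

## Compound list

1 | 1,2,4,5-tetramethoxybenzene | COc1cc(OC)c(OC)cc1OC | starting material
2 | (2,3,5,6-tetramethoxyphenyl)lithium | [Li]c1c(OC)c(OC)cc(OC)c1OC | intermediate
3 | (2,3,5,6-tetramethoxyphenyl)methanol | OCc1c(OC)c(OC)cc(OC)c1OC | intermediate
4 | 3-(bromomethyl)-1,2,4,5-tetramethoxybenzene | BrCc1c(OC)c(OC)cc(OC)c1OC | intermediate
5 | (E)-but-2-enal (crotonaldehyde) | C/C=C/C=O | starting material
6 | (E)-1-(tert-butyldimethylsilyloxy)buta-1,3-diene | C=C/C=C/O[Si](C)(C)C(C)(C)C | intermediate
7 | (R)-pulegone, (5R)-5-methyl-2-(propan-2-ylidene)cyclohexan-1-one | C[C@@H]1CCC(=C(C)C)C(=O)C1 | starting material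
8 | (6R)-2,2,6-trimethyl-1-oxaspiro[2.5]octan-4-one (spiro epimers) | C[C@@H]1CCC2(OC2(C)C)C(=O)C1 | intermediate
9 | (5R)-5-methyl-2-(phenylsulfanyl)cyclohexan-1-one (C2 epimers) | C[C@@H]1CCC(Sc2ccccc2)C(=O)C1 | intermediate
10 | (5R)-5-methyl-2-(phenylsulfinyl)cyclohexan-1-one | C[C@@H]1CCC(S(=O)c2ccccc2)C(=O)C1 | intermediate
11 | (R)-5-methylcyclohex-2-en-1-one | C[C@@H]1CC=CC(=O)C1 | intermediate
12 | lithium dienolate of 11 (O–Li on C1, C1=C6 and C2=C3) | C[C@@H]1CC=CC(O[Li])=C1 | intermediate
13 | (5R,6S)-5-methyl-6-[(2,3,5,6-tetramethoxyphenyl)methyl]cyclohex-2-en-1-one | C[C@@H]1CC=CC(=O)[C@H]1Cc1c(OC)c(OC)cc(OC)c1OC | intermediate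
14 | lithium dienolate of 13 (O–Li on C1, C1=C6 and C2=C3) | C[C@@H]1CC=CC(O[Li])=C1Cc1c(OC)c(OC)cc(OC)c1OC | intermediate
15 | (5R,6R)-5,6-dimethyl-6-[(2,3,5,6-tetramethoxyphenyl)methyl]cyclohex-2-en-1-one | C[C@@H]1CC=CC(=O)[C@]1(C)Cc1c(OC)c(OC)cc(OC)c1OC | intermediate
16 | (1R,3R,4R,6R)-3,4-dimethyl-3-[(2,3,5,6-tetramethoxyphenyl)methyl]-7-oxabicyclo[4.1.0]heptan-2-one | C[C@@H]1C[C@H]2O[C@H]2C(=O)[C@]1(C)Cc1c(OC)c(OC)cc(OC)c1OC | intermediate
17 | C2 hydrazone of 16 | C[C@@H]1C[C@H]2O[C@H]2C(=NN)[C@]1(C)Cc1c(OC)c(OC)cc(OC)c1OC | intermediate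
18 | (1R,4R,5R)-4,5-dimethyl-4-[(2,3,5,6-tetramethoxyphenyl)methyl]cyclohex-2-en-1-ol | C[C@@H]1C[C@@H](O)C=C[C@]1(C)Cc1c(OC)c(OC)cc(OC)c1OC | intermediate
19 | (4R,5R)-4,5-dimethyl-4-[(2,3,5,6-tetramethoxyphenyl)methyl]cyclohex-2-en-1-one | C[C@@H]1CC(=O)C=C[C@]1(C)Cc1c(OC)c(OC)cc(OC)c1OC | intermediate
20 | (4R,5R)-2-iodo-4,5-dimethyl-4-[(2,3,5,6-tetramethoxyphenyl)methyl]cyclohex-2-en-1-one | C[C@@H]1CC(=O)C(I)=C[C@]1(C)Cc1c(OC)c(OC)cc(OC)c1OC | intermediate
21 | (4R,5R)-2,4,5-trimethyl-4-[(2,3,5,6-tetramethoxyphenyl)methyl]cyclohex-2-en-1-one | CC1=C[C@](C)(Cc2c(OC)c(OC)cc(OC)c2OC)[C@H](C)CC1=O | intermediate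
22 | (3R,4R,4aS,8S,8aR)-8-[(tert-butyldimethylsilyl)oxy]-3,4,8a-trimethyl-4-[(2,3,5,6-tetramethoxyphenyl)methyl]-3,4,4a,5,8,8a-hexahydronaphthalen-1(2H)-one | [C@H]1(O[Si](C)(C)C(C)(C)C)C=CC[C@H]2[C@](C)(Cc3c(OC)c(OC)cc(OC)c3OC)[C@H](C)CC(=O)[C@@]12C | intermediate
23 | (3R,4R,4aS,8S,8aR)-8-[(tert-butyldimethylsilyl)oxy]-3,4,8a-trimethyl-4-[(2,3,5,6-tetramethoxyphenyl)methyl]octahydronaphthalen-1(2H)-one | [C@H]1(O[Si](C)(C)C(C)(C)C)CCC[C@H]2[C@](C)(Cc3c(OC)c(OC)cc(OC)c3OC)[C@H](C)CC(=O)[C@@]12C | intermediate
24 | C6 hydrazone of 23 | [C@H]1(O[Si](C)(C)C(C)(C)C)CCC[C@H]2[C@](C)(Cc3c(OC)c(OC)cc(OC)c3OC)[C@H](C)CC(=NN)[C@@]12C | intermediate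
25 | tert-butyldimethyl{[(1S,4aS,5R,6R,8aR)-5,6,8a-trimethyl-5-[(2,3,5,6-tetramethoxyphenyl)methyl]decahydronaphthalen-1-yl]oxy}silane | [C@H]1(O[Si](C)(C)C(C)(C)C)CCC[C@H]2[C@](C)(Cc3c(OC)c(OC)cc(OC)c3OC)[C@H](C)CC[C@@]12C | intermediate
26 | (1S,4aS,5R,6R,8aR)-5,6,8a-trimethyl-5-[(2,3,5,6-tetramethoxyphenyl)methyl]decahydronaphthalen-1-ol | [C@H]1(O)CCC[C@H]2[C@](C)(Cc3c(OC)c(OC)cc(OC)c3OC)[C@H](C)CC[C@@]12C | intermediate
27 | (4aS,5R,6R,8aR)-5,6,8a-trimethyl-5-[(2,3,5,6-tetramethoxyphenyl)methyl]octahydronaphthalen-1(2H)-one | O=C1CCC[C@H]2[C@](C)(Cc3c(OC)c(OC)cc(OC)c3OC)[C@H](C)CC[C@@]12C | intermediate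
28 | 1,2,4,5-tetramethoxy-3-{[(1R,2R,4aR,8aS)-1,2,4a-trimethyl-5-methylidenedecahydronaphthalen-1-yl]methyl}benzene | C=C1CCC[C@H]2[C@](C)(Cc3c(OC)c(OC)cc(OC)c3OC)[C@H](C)CC[C@@]12C | intermediate
29 | 2,5-dimethoxy-3-{[(1R,2R,4aR,8aS)-1,2,4a-trimethyl-5-methylidenedecahydronaphthalen-1-yl]methyl}cyclohexa-2,5-diene-1,4-dione | C=C1CCC[C@H]2[C@](C)(CC3=C(OC)C(=O)C=C(OC)C3=O)[C@H](C)CC[C@@]12C | intermediate
30 | 2-hydroxy-5-methoxy-3-{[(1R,2R,4aR,8aS)-1,2,4a-trimethyl-5-methylidenedecahydronaphthalen-1-yl]methyl}cyclohexa-2,5-diene-1,4-dione | C=C1CCC[C@H]2[C@](C)(CC3=C(O)C(=O)C=C(OC)C3=O)[C@H](C)CC[C@@]12C | target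

## Step count and least certain steps

Total: 20 steps. Longest linear sequence: 17 steps (7 → 30, steps 4–20); steps 1–2 (bromide 4) and step 3 (diene 6) are side branches.

**Step 14 (key step).** The likely failure is that cycloaddition at C10, which is next to the quaternary C9 and opposite an α-methyl, is too slow. Lewis-acid degradation of the silyl dienol ether, or a stepwise Mukaiyama–Michael path that ends in an open-chain adduct after silyl loss, would then take over. The fallback is a stepwise annulation from 21.
- Copper-catalysed (CuBr·SMe2) conjugate addition of [3-(1,3-dioxolan-2-yl)propyl]magnesium chloride in the presence of Me3SiCl, axial and anti to the arylmethyl group, followed by mild hydrolysis, would give the keto acetal (3R,4R,5R)-3-[3-(1,3-dioxolan-2-yl)propyl]-2,4,5-trimethyl-4-[(2,3,5,6-tetramethoxyphenyl)methyl]cyclohexan-1-one F1.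
- Aqueous HCl in THF would free the aldehyde and close C4–C5 by intramolecular aldol addition to the ketol F2. The axial side chain should favour closure on its own face, hence a cis fusion, but this has to be confirmed.
- Silylation (TBSOTf, 2,6-lutidine) would give the silyl ether F3, which is 23 and/or its C4 epimer.
- The conditions of step 16 would give the alcohol F4, and Dess–Martin oxidation would rejoin the route at 27.

**Step 8.** The hindered tertiary α′-hydrogen of 13 may be removed slowly. Proton exchange or γ-deprotonation could then divert the alkylation, or the methyl group could enter with insufficient face selectivity, and the quaternary C9 cannot be corrected later. The fallback generates the enolate regiospecifically on a saturated ring, setting out from 4.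
- Zinc insertion (Zn, LiCl, THF) would give the benzylic zinc bromide F5.
- Negishi coupling with 2-iodocyclohex-2-en-1-one (Pd(PPh3)4) would give 2-[(2,3,5,6-tetramethoxyphenyl)methyl]cyclohex-2-en-1-one F6.
- Copper-catalysed asymmetric conjugate addition of Me3Al (copper thiophene-2-carboxylate, C5H3CuO2S, with the phosphoramidite antipode that gives the 3R centre) and trapping with Me3SiOTf would give the silyl enol ether F7.
- MeLi then MeI would give (2R,3R)-2,3-dimethyl-2-[(2,3,5,6-tetramethoxyphenyl)methyl]cyclohexan-1-one F8, with the methyl trans to the ring methyl.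
- LiN(iPr)2/Me3SiCl would give the silyl enol ether F9, and Saegusa–Ito dehydrogenation with Pd(OAc)2 would rejoin the route at 15.

**Step 10.** Hydrazone formation at a carbonyl flanked by the quaternary carbon may be slow, and the vinyl diazene may decompose by other paths, so the transposition could be low-yielding. The fallback moves the oxygen by an allylic ester shift, from 15.
- NaBH4/CeCl3·7H2O would give the allylic alcohol F10, and Ac2O/DMAP its acetate F11.
- Catalytic PdCl2(MeCN)2 (divalent palladium) would equilibrate F11 by 1,3-acetoxy shift toward the less congested acetate F12.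
- K2CO3/MeOH would give the alcohol F13 (18 and/or its carbinol epimer), and Dess–Martin oxidation would rejoin the route at 19.

**Step 16.** Hydrazone formation at the C6 ketone next to the quaternary C5 may be incomplete, and premature loss of the silyl group in hot alkali would open ring A by retro-aldol cleavage. The fallback removes the oxygen through an enol triflate, from 23.
- KN(SiMe3)2 and PhNTf2 would give the C6–C7 enol triflate F14.
- Pd(OAc)2, PPh3, Bu3N and HCO2H would reduce it to the alkene F15.
- Hydrogenation over Pd/C would give 25, and the acid methanolysis of step 16 would rejoin the route at 26.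

## Further compounds

F1 | step 14 | (3R,4R,5R)-3-[3-(1,3-dioxolan-2-yl)propyl]-2,4,5-trimethyl-4-[(2,3,5,6-tetramethoxyphenyl)methyl]cyclohexan-1-one (C2 epimers) | O1CCOC1CCC[C@H]1[C@](C)(Cc2c(OC)c(OC)cc(OC)c2OC)[C@H](C)CC(=O)C1C
F2 | step 14 | cis-fused ketol, 8-hydroxy analogue of 23 without silyl group (C4 epimers in decalin numbering) | OC1CCC[C@H]2[C@](C)(Cc3c(OC)c(OC)cc(OC)c3OC)[C@H](C)CC(=O)[C@@]12C
F3 | step 14 | tert-butyldimethylsilyl ether of F2 (23 and/or its C4 epimer) | CC(C)(C)[Si](C)(C)OC1CCC[C@H]2[C@](C)(Cc3c(OC)c(OC)cc(OC)c3OC)[C@H](C)CC(=O)[C@@]12C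
F4 | step 14 | (4aS,5R,6R,8aR)-5,6,8a-trimethyl-5-[(2,3,5,6-tetramethoxyphenyl)methyl]decahydronaphthalen-1-ol (C1 epimers; 26 and/or its epimer) | OC1CCC[C@H]2[C@](C)(Cc3c(OC)c(OC)cc(OC)c3OC)[C@H](C)CC[C@@]12C
F5 | step 8 | [(2,3,5,6-tetramethoxyphenyl)methyl]zinc bromide | Br[Zn]Cc1c(OC)c(OC)cc(OC)c1OC
F6 | step 8 | 2-[(2,3,5,6-tetramethoxyphenyl)methyl]cyclohex-2-en-1-one | O=C1CCCC=C1Cc1c(OC)c(OC)cc(OC)c1OC
F7 | step 8 | trimethyl({(3R)-3-methyl-2-[(2,3,5,6-tetramethoxyphenyl)methyl]cyclohex-1-en-1-yl}oxy)silane | C[C@@H]1CCCC(O[Si](C)(C)C)=C1Cc1c(OC)c(OC)cc(OC)c1OC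
F8 | step 8 | (2R,3R)-2,3-dimethyl-2-[(2,3,5,6-tetramethoxyphenyl)methyl]cyclohexan-1-one | C[C@@H]1CCCC(=O)[C@]1(C)Cc1c(OC)c(OC)cc(OC)c1OC
F9 | step 8 | trimethyl({(5R,6R)-5,6-dimethyl-6-[(2,3,5,6-tetramethoxyphenyl)methyl]cyclohex-1-en-1-yl}oxy)silane | C[C@@H]1CCC=C(O[Si](C)(C)C)[C@]1(C)Cc1c(OC)c(OC)cc(OC)c1OC
F10 | step 10 | (5R,6R)-5,6-dimethyl-6-[(2,3,5,6-tetramethoxyphenyl)methyl]cyclohex-2-en-1-ol (C1 epimers) | C[C@@H]1CC=CC(O)[C@]1(C)Cc1c(OC)c(OC)cc(OC)c1OC
F11 | step 10 | (5R,6R)-5,6-dimethyl-6-[(2,3,5,6-tetramethoxyphenyl)methyl]cyclohex-2-en-1-yl acetate (C1 epimers) | C[C@@H]1CC=CC(OC(C)=O)[C@]1(C)Cc1c(OC)c(OC)cc(OC)c1OC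
F12 | step 10 | (4R,5R)-4,5-dimethyl-4-[(2,3,5,6-tetramethoxyphenyl)methyl]cyclohex-2-en-1-yl acetate (C1 epimers) | C[C@@H]1CC(OC(C)=O)C=C[C@]1(C)Cc1c(OC)c(OC)cc(OC)c1OC
F13 | step 10 | (4R,5R)-4,5-dimethyl-4-[(2,3,5,6-tetramethoxyphenyl)methyl]cyclohex-2-en-1-ol (C1 epimers; 18 and/or its epimer) | C[C@@H]1CC(O)C=C[C@]1(C)Cc1c(OC)c(OC)cc(OC)c1OC
F14 | step 16 | C6–C7 enol trifluoromethanesulfonate of 23 | [C@H]1(O[Si](C)(C)C(C)(C)C)CCC[C@H]2[C@](C)(Cc3c(OC)c(OC)cc(OC)c3OC)[C@H](C)C=C(OS(=O)(=O)C(F)(F)F)[C@@]12C
F15 | step 16 | C6–C7 alkene, 6,7-didehydro analogue of 25 | [C@H]1(O[Si](C)(C)C(C)(C)C)CCC[C@H]2[C@](C)(Cc3c(OC)c(OC)cc(OC)c3OC)[C@H](C)C=C[C@@]12C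
A1 | alternative 1 | cis-fused octalin with C9 formyl group, C4 tert-butyldimethylsilyl ether and C6=C7 double bond | [C@@H]1(O[Si](C)(C)C(C)(C)C)CCC[C@H]2[C@](C)(C=O)[C@H](C)C=C[C@@]12C
A2 | alternative 1 | (2E,7R,8Z,10E)-7-[(tert-butyldimethylsilyl)oxy]-2,8-dimethyldodeca-2,8,10-trienal | O=C/C(C)=C/CCC[C@@H](O[Si](C)(C)C(C)(C)C)/C(C)=C\C=C\C
A3 | alternative 2 | rearranged cis-decalin tetramethoxyarene with C4 methylidene (identical with 28) | C=C1CCC[C@H]2[C@](C)(Cc3c(OC)c(OC)cc(OC)c3OC)[C@H](C)CC[C@@]12C
A4 | alternative 2 | 1,2,4,5-tetramethoxy-3-[(2E,6E)-3,7,11-trimethyldodeca-2,6,10-trien-1-yl]benzene | CC(C)=CCC/C(C)=C/CC/C(C)=C/Cc1c(OC)c(OC)cc(OC)c1OC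
A5 | alternative 3 | cis-decalin with C4 ethylene ketal, C5 methyl and C8 ketone | O1CCOC12CCC[C@H]3[C@](C)(Cc4c(OC)c(OC)cc(OC)c4OC)C(=O)CC[C@@]23C
A6 | alternative 3 | ring-A ketal with C5 exocyclic methylene and a vinyl ketone on C9 | C=C1C2(OCCO2)CCC[C@H]1[C@](C)(Cc1c(OC)c(OC)cc(OC)c1OC)C(=O)C=C
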